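**Retrosynthetic overview**
1. Last fragment union: the hindered tertiary aryl ester at C7–O, formed from a bicyclic C13 isochromenone (as its tertiary TMS ether) and a C9 orsellinate-type aroyl fluoride. Only acetal removal follows.
2. Bicyclic core from one acyclic vinyl ketone/ynone chain: an amine-catalysed Rauhut–Currier closure forms the carbocycle first (C8a–C4a), then an oxa-6π-electrocyclisation closes the 2H-pyran (O2–C1).
3. Acyclic chain: C7 carbinol by chelation-controlled addition of lithiated methoxyallene (an acryloyl anion equivalent) to an α-MOM-oxy methyl ketone. C6 comes from methyl (R)-glycidate, opened by the acetylide of a crotonaldehyde/ethynyl Grignard adduct.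
4. Aryl part: the benzene ring is built first, in its own branch, by dianion self-condensation of methyl acetoacetate (methyl orsellinate), followed by MOM and methyl ether formation, saponification and conversion to the acyl fluoride.

Assumption: the SMILES is read as (6R,7S) with the two oxygens trans (isochromene locants: C1H2, O2, C3 propenyl, C4, C4a, C5H2, C6 OH, C7 Me/O-acyl, C8 C=O, C8a), and the carbinol carbon of the alkyne fragment is carried as both epimers until it is oxidised in step 11.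

**Route**

Step 1
Reactants: 1 methyl acetoacetate (2 equiv)
Product: 4 methyl orsellinate (methyl 2,4-dihydroxy-6-methylbenzoate), via methyl acetoacetate dianion 2 (not isolated), via methyl 3,5,7-trioxooctanoate 3 (not isolated)
Conditions: NaH, THF, 0 °C; n-BuLi, 0 °C; rt, then reflux; 2 M HCl
Reagents that add atoms: none
Why: Claisen self-condensation of the dianion γ-carbon on the ester of a second molecule gives the triketo ester, whose C2 carbanion closes onto the C7 ketone (aldol condensation) and aromatises by loss of water, which can only give the orsellinate pattern.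

Step 2
Reactants: 4 methyl orsellinate
Product: 5 methyl 2-hydroxy-4-(methoxymethoxy)-6-methylbenzoate
Conditions: MOMCl (1.1 equiv), iPr2NEt, CH2Cl2, 0 °C
Reagents that add atoms: chloromethyl methyl ether (MOMCl), COCCl
Why: O-alkylation (acetal formation) goes to the free, more acidic 4-OH because the 2-OH is tied up in a hydrogen bond to the ester.

Step 3
Reactants: 5 methyl 2-hydroxy-4-(methoxymethoxy)-6-methylbenzoate
Product: 6 methyl 2-methoxy-4-(methoxymethoxy)-6-methylbenzoate
Conditions: MeI, K2CO3, DMF, 50 °C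
Reagents that add atoms: iodomethane, CI
Why: Williamson etherification of the remaining hydrogen-bonded phenol under forcing carbonate/DMF conditions.

Step 4
Reactants: 6 methyl 2-methoxy-4-(methoxymethoxy)-6-methylbenzoate
Product: 7 2-methoxy-4-(methoxymethoxy)-6-methylbenzoic acid
Conditions: KOH, DMSO/H2O (4:1), 90 °C; then 1 M HCl to pH 4, 0 °C
Reagents that add atoms: potassium hydroxide, [K+].[OH-]
Why: Saponification of the di-ortho-substituted ester needs hot hydroxide in DMSO, to which the aryl MOM and methyl ethers are inert.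

Step 5
Reactants: 7 2-methoxy-4-(methoxymethoxy)-6-methylbenzoic acid
Product: 8 2-methoxy-4-(methoxymethoxy)-6-methylbenzoyl fluoride
Conditions: cyanuric fluoride (0.4 equiv), pyridine, CH2Cl2, −20 °C → rt
Reagents that add atoms: cyanuric fluoride, Fc1nc(F)nc(F)n1
Why: Deoxyfluorination of the acid (acyl substitution via the acyloxytriazine) under non-acidic conditions gives a small, isolable acyl fluoride that tolerates the MOM acetal and suits a hindered ester.

Step 6
Reactants: 9 (E)-but-2-enal (crotonaldehyde), 10 ethynylmagnesium bromide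
Product: 12 triethyl{[(4E)-hex-4-en-1-yn-3-yl]oxy}silane (racemic), via bromomagnesium (4E)-hex-4-en-1-yn-3-olate 11 (not isolated)
Conditions: THF, 0 °C; then TESCl, imidazole (0.2 equiv), 0 °C → rt
Reagents that add atoms: chlorotriethylsilane (TESCl), CC[Si](Cl)(CC)CC
Why: 1,2-Grignard addition of the acetylide to the enal followed by silylation of the magnesium alkoxide in the same flask; the carbinol centre is racemic on purpose because it becomes a ketone in step 11.

Step 7
Reactants: 12 triethyl{[(4E)-hex-4-en-1-yn-3-yl]oxy}silane, 13 methyl (2R)-oxirane-2-carboxylate (methyl (R)-glycidate)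
Product: 15 methyl (2R,7E)-2-hydroxy-6-(triethylsilyloxy)non-7-en-4-ynoate (both C6 epimers), via lithium acetylide 14 (not isolated)
Conditions: n-BuLi, THF, −78 °C; BF3·OEt2, −78 °C; then 13, −78 °C; sat. aq. NH4Cl
Reagents that add atoms: none
Why: Yamaguchi–Hirao epoxide alkynylation: the alkynyl–BF3 species attacks by SN2 at the unsubstituted C3 (C2 is deactivated by the ester) and spares the ester, so the C2–O bond and its R configuration (C6 of the target) come unchanged from the chiral pool.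

Step 8
Reactants: 15 methyl (2R,7E)-2-hydroxy-6-(triethylsilyloxy)non-7-en-4-ynoate
Product: 16 methyl (2R,7E)-2-(methoxymethoxy)-6-(triethylsilyloxy)non-7-en-4-ynoate
Conditions: MOMCl, iPr2NEt, Bu4NI (cat.), CH2Cl2, 0 °C → rt
Reagents that add atoms: chloromethyl methyl ether (MOMCl), COCCl
Why: Acetal protection of the secondary alcohol installs the chelating ether needed in step 10 without touching the stereocentre.

Step 9
Reactants: 16 methyl (2R,7E)-2-(methoxymethoxy)-6-(triethylsilyloxy)non-7-en-4-ynoate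
Product: 18 (3R,8E)-3-(methoxymethoxy)-7-(triethylsilyloxy)dec-8-en-5-yn-2-one, via Weinreb amide 17 (not isolated)
Conditions: MeNH(OMe)·HCl, iPrMgCl, THF, −20 °C; then MeMgBr, 0 °C; sat. aq. NH4Cl
Reagents that add atoms: methylmagnesium bromide, C[Mg]Br; N,O-dimethylhydroxylamine hydrochloride, CNOC.Cl (its atoms are in 17 only)
Why: One-pot Weinreb ketone synthesis: the magnesium amide converts the ester into the N-methoxy-N-methylamide, whose magnesium chelate with MeMgBr collapses to the methyl ketone only on work-up, so there is no over-addition and the α-stereocentre is not enolised.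

Step 10
Reactants: 18 (3R,8E)-3-(methoxymethoxy)-7-(triethylsilyloxy)dec-8-en-5-yn-2-one, 19 1-methoxypropa-1,2-diene (methoxyallene)
Product: 22 (4S,5R,10E)-4,9-dihydroxy-5-(methoxymethoxy)-4-methyldodeca-1,10-dien-7-yn-3-one (both C9 epimers), via 1-lithio-1-methoxyallene 20 (not isolated), via methoxyallenyl carbinol 21 (not isolated)
Conditions: 19, n-BuLi, Et2O, −78 °C; then 18, Et2O, −78 °C; then 1 M HCl, THF, 0 °C → rt
Reagents that add atoms: water, O
Why: Lithiated methoxyallene is an acryloyl anion equivalent that adds 1,2 under Cram-chelate control (lithium bridges the ketone and MOM oxygens, the C4 chain shields one face, attack comes from the hydrogen side) to give the (4S) carbinol, which is C7 of the target with its oxygen trans to O6, and aqueous acid then hydrolyses the enol ether to the vinyl ketone and removes the TES group.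

Step 11
Reactants: 22 (4S,5R,10E)-4,9-dihydroxy-5-(methoxymethoxy)-4-methyldodeca-1,10-dien-7-yn-3-one
Product: 23 (4S,5R,10E)-4-hydroxy-5-(methoxymethoxy)-4-methyldodeca-1,10-dien-7-yne-3,9-dione
Conditions: MnO2 (excess), CH2Cl2, rt; filtered and used at once
Reagents that add atoms: none
Why: MnO2 oxidises only the doubly activated (allylic and propargylic) secondary alcohol and leaves the tertiary alcohol, the vinyl ketone and the MOM ether alone.

Step 12
Reactants: 23 (4S,5R,10E)-4-hydroxy-5-(methoxymethoxy)-4-methyldodeca-1,10-dien-7-yne-3,9-dione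
Product: 26 (6R,7S)-6-(methoxymethoxy)-7-methyl-3-[(1E)-prop-1-en-1-yl]-7-(trimethylsilyloxy)-6,7-dihydro-1H-isochromen-8(5H)-one, via trimethylsilyl ether 24 (not isolated), via exocyclic dienone 25 (not isolated)
Conditions: TMSOTf (1.05 equiv), iPr2NEt, CH2Cl2, −78 °C; then DABCO (0.3 equiv), 0.02 M, −78 °C → rt
Reagents that add atoms: trimethylsilyl trifluoromethanesulfonate (TMSOTf), C[Si](C)(C)OS(=O)(=O)C(F)(F)F
Why: After silylation of the tertiary OH (which would otherwise add 5-exo to the ynone), DABCO adds reversibly to the vinyl ketone, the enolate closes the carbocycle by 6-exo-dig Michael addition to the ynone and expels DABCO (Rauhut–Currier cycloisomerisation), and the resulting (Z)-1-oxatriene undergoes oxa-6π-electrocyclisation to the 2H-pyran, with both stereocentres as spectators.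

Step 13
Reactants: 26 (6R,7S)-6-(methoxymethoxy)-7-methyl-3-[(1E)-prop-1-en-1-yl]-7-(trimethylsilyloxy)-6,7-dihydro-1H-isochromen-8(5H)-one, 8 2-methoxy-4-(methoxymethoxy)-6-methylbenzoyl fluoride
Product: 27 (6R,7S)-6-(methoxymethoxy)-7-methyl-8-oxo-3-[(1E)-prop-1-en-1-yl]-5,6,7,8-tetrahydro-1H-isochromen-7-yl 2-methoxy-4-(methoxymethoxy)-6-methylbenzoate
Conditions: 8 (1.5 equiv), Bu4N[Ph3SiF2] (0.1 equiv), THF, 0 °C → rt
Reagents that add atoms: none
Why: Fluoride-catalysed acyl transfer: fluoride strips the TMS group to give a naked tertiary alkoxide that attacks the compact acyl fluoride and releases fluoride again (driven by the Si–F bond), the alkoxide route being the standard one to hindered tertiary aryl esters, and no stereocentre is touched.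

Step 14
Reactants: 27 (6R,7S)-6-(methoxymethoxy)-7-methyl-8-oxo-3-[(1E)-prop-1-en-1-yl]-5,6,7,8-tetrahydro-1H-isochromen-7-yl 2-methoxy-4-(methoxymethoxy)-6-methylbenzoate
Product: 29 (6R,7S)-6-hydroxy-7-methyl-8-oxo-3-[(1E)-prop-1-en-1-yl]-5,6,7,8-tetrahydro-1H-isochromen-7-yl 4-hydroxy-2-methoxy-6-methylbenzoate (CNP0187389.3), via bis(bromomethyl) ether 28 (not isolated)
Conditions: Me2BBr, CH2Cl2, −78 °C; then THF/sat. aq. NaHCO3, 0 °C
Reagents that add atoms: dimethylboron bromide, CB(C)Br (its bromine is in 28 only)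
Why: Lewis-acid acetal cleavage: Me2BBr turns both MOM ethers into bromomethyl ethers at −78 °C, which hydrolyse on cold bicarbonate work-up, while the aryl methyl ether, the hindered ester, the dienyl ether and the E-propenyl group are inert.

**Compound list**
1 | methyl acetoacetate (methyl 3-oxobutanoate) | CC(=O)CC(=O)OC | starting material
2 | methyl acetoacetate dianion (sodium lithium salt) | [Na+].[Li+].[CH2-]C(=O)[CH-]C(=O)OC | intermediate
3 | methyl 3,5,7-trioxooctanoate (present as its enolate) | COC(=O)CC(=O)CC(=O)CC(C)=O | intermediate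
4 | methyl orsellinate (methyl 2,4-dihydroxy-6-methylbenzoate) | COC(=O)c1c(C)cc(O)cc1O | intermediate
5 | methyl 2-hydroxy-4-(methoxymethoxy)-6-methylbenzoate | COCOc1cc(C)c(C(=O)OC)c(O)c1 | intermediate
6 | methyl 2-methoxy-4-(methoxymethoxy)-6-methylbenzoate | COCOc1cc(C)c(C(=O)OC)c(OC)c1 | intermediate
7 | 2-methoxy-4-(methoxymethoxy)-6-methylbenzoic acid | COCOc1cc(C)c(C(=O)O)c(OC)c1 | intermediate
8 | 2-methoxy-4-(methoxymethoxy)-6-methylbenzoyl fluoride | COCOc1cc(C)c(C(=O)F)c(OC)c1 | intermediate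
9 | (E)-but-2-enal (crotonaldehyde) | C/C=C/C=O | starting material
10 | ethynylmagnesium bromide | C#C[Mg]Br | starting material
11 | bromomagnesium (4E)-hex-4-en-1-yn-3-olate (racemic) | C/C=C/C(C#C)O[Mg]Br | intermediate
12 | triethyl{[(4E)-hex-4-en-1-yn-3-yl]oxy}silane (racemic) | C/C=C/C(C#C)O[Si](CC)(CC)CC | intermediate
13 | methyl (2R)-oxirane-2-carboxylate (methyl (R)-glycidate) | COC(=O)[C@H]1CO1 | starting material
14 | [(4E)-3-(triethylsilyloxy)hex-4-en-1-yn-1-yl]lithium | [Li]C#CC(O[Si](CC)(CC)CC)/C=C/C | intermediate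
15 | methyl (2R,7E)-2-hydroxy-6-(triethylsilyloxy)non-7-en-4-ynoate (both C6 epimers) | COC(=O)[C@H](O)CC#CC(O[Si](CC)(CC)CC)/C=C/C | intermediate
16 | methyl (2R,7E)-2-(methoxymethoxy)-6-(triethylsilyloxy)non-7-en-4-ynoate | COC(=O)[C@H](OCOC)CC#CC(O[Si](CC)(CC)CC)/C=C/C | intermediate
17 | (2R,7E)-N-methoxy-2-(methoxymethoxy)-N-methyl-6-(triethylsilyloxy)non-7-en-4-ynamide | CON(C)C(=O)[C@H](OCOC)CC#CC(O[Si](CC)(CC)CC)/C=C/C | intermediate
18 | (3R,8E)-3-(methoxymethoxy)-7-(triethylsilyloxy)dec-8-en-5-yn-2-one | CC(=O)[C@H](OCOC)CC#CC(O[Si](CC)(CC)CC)/C=C/C | intermediate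
19 | 1-methoxypropa-1,2-diene (methoxyallene) | COC=C=C | starting material
20 | (1-methoxypropa-1,2-dien-1-yl)lithium | COC([Li])=C=C | intermediate
21 | (4S,5R,10E)-3-methoxy-5-(methoxymethoxy)-4-methyl-9-(triethylsilyloxy)dodeca-1,2,10-trien-7-yn-4-ol | C=C=C(OC)[C@@](C)(O)[C@H](OCOC)CC#CC(O[Si](CC)(CC)CC)/C=C/C | intermediate
22 | (4S,5R,10E)-4,9-dihydroxy-5-(methoxymethoxy)-4-methyldodeca-1,10-dien-7-yn-3-one (both C9 epimers) | C=CC(=O)[C@@](C)(O)[C@H](OCOC)CC#CC(O)/C=C/C | intermediate
23 | (4S,5R,10E)-4-hydroxy-5-(methoxymethoxy)-4-methyldodeca-1,10-dien-7-yne-3,9-dione | C=CC(=O)[C@@](C)(O)[C@H](OCOC)CC#CC(=O)/C=C/C | intermediate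
24 | (4S,5R,10E)-5-(methoxymethoxy)-4-methyl-4-(trimethylsilyloxy)dodeca-1,10-dien-7-yne-3,9-dione | C=CC(=O)[C@@](C)(O[Si](C)(C)C)[C@H](OCOC)CC#CC(=O)/C=C/C | intermediate
25 | (3Z,5R,6S)-5-(methoxymethoxy)-6-methyl-2-methylidene-3-[(3E)-2-oxopent-3-en-1-ylidene]-6-(trimethylsilyloxy)cyclohexan-1-one | C=C1C(=O)[C@@](C)(O[Si](C)(C)C)[C@H](OCOC)C/C1=C/C(=O)/C=C/C | intermediate
26 | (6R,7S)-6-(methoxymethoxy)-7-methyl-3-[(1E)-prop-1-en-1-yl]-7-(trimethylsilyloxy)-6,7-dihydro-1H-isochromen-8(5H)-one | C/C=C/C1=CC2=C(CO1)C(=O)[C@@](C)(O[Si](C)(C)C)[C@H](OCOC)C2 | intermediate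
27 | (6R,7S)-6-(methoxymethoxy)-7-methyl-8-oxo-3-[(1E)-prop-1-en-1-yl]-5,6,7,8-tetrahydro-1H-isochromen-7-yl 2-methoxy-4-(methoxymethoxy)-6-methylbenzoate | C/C=C/C1=CC2=C(CO1)C(=O)[C@@](C)(OC(=O)c1c(C)cc(OCOC)cc1OC)[C@H](OCOC)C2 | intermediate
28 | (6R,7S)-6-(bromomethoxy)-7-methyl-8-oxo-3-[(1E)-prop-1-en-1-yl]-5,6,7,8-tetrahydro-1H-isochromen-7-yl 4-(bromomethoxy)-2-methoxy-6-methylbenzoate | C/C=C/C1=CC2=C(CO1)C(=O)[C@@](C)(OC(=O)c1c(C)cc(OCBr)cc1OC)[C@H](OCBr)C2 | intermediate
29 | (6R,7S)-6-hydroxy-7-methyl-8-oxo-3-[(1E)-prop-1-en-1-yl]-5,6,7,8-tetrahydro-1H-isochromen-7-yl 4-hydroxy-2-methoxy-6-methylbenzoate | C/C=C/C1=CC2=C(CO1)C(=O)[C@@](C)(OC(=O)c1c(C)cc(O)cc1OC)[C@H](O)C2 | target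

**Step count**
Total: 14 steps. Longest linear sequence: 9 steps (steps 6–14, from crotonaldehyde and ethynylmagnesium bromide), which is 9/14 of the total. The arene branch (steps 1–5) lies outside it.

**Steps most likely to fail, each with a fallback**

Step 12 (cascade ring formation). The ammonium enolate may oligomerise, or DABCO may be held on the ynone. The fallback sets out from 22 and comes back at 26, and replaces nucleophilic catalysis by a stoichiometric Mannich relay. Me2NH (THF, 0 °C) adds to the vinyl ketone of 22 to give (4S,5R,10E)-1-(dimethylamino)-4,9-dihydroxy-5-(methoxymethoxy)-4-methyldodec-10-en-7-yn-3-one F1. MnO2 then gives (4S,5R,10E)-1-(dimethylamino)-4-hydroxy-5-(methoxymethoxy)-4-methyldodec-10-en-7-yne-3,9-dione F2. TMSOTf/iPr2NEt followed by LiHMDS (THF, −78 °C) closes the carbocycle by intramolecular Michael addition of the only available ketone enolate to the ynone, giving (5R,6S)-2-[(dimethylamino)methyl]-5-(methoxymethoxy)-6-methyl-3-[(3E)-2-oxopent-3-en-1-ylidene]-6-(trimethylsilyloxy)cyclohexan-1-one F3. MeI and then NaHCO3 eliminate trimethylamine to the exocyclic dienone 25, which electrocyclises to 26.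

Step 10 (diastereoselectivity at C7). A lithium chelate is looser than a magnesium one, so the ratio may be poor. The fallback sets out from 18 and comes back at 22, and uses a Grignard reagent for the stereo-determining addition. Ethynylmagnesium bromide 10 (THF, −78 °C, tight magnesium chelate) gives (3R,4R,9E)-4-(methoxymethoxy)-3-methyl-8-(triethylsilyloxy)undec-9-ene-1,6-diyn-3-ol F4. Ph3PAuNTf2-catalysed hydration of the terminal, hydroxyl-flanked alkyne (aq. dioxane, rt) gives (3S,4R,9E)-3-hydroxy-4-(methoxymethoxy)-3-methyl-8-(triethylsilyloxy)undec-9-en-6-yn-2-one F5; selectivity over the internal alkyne is the weak point of this fallback. Mannich-type α-methylenation ((CH2O)n, N-methylanilinium trifluoroacetate, THF, reflux) gives (4S,5R,10E)-4-hydroxy-5-(methoxymethoxy)-4-methyl-9-(triethylsilyloxy)dodeca-1,10-dien-7-yn-3-one F6, and 1 M HCl/THF removes the TES group to give 22.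

Step 13 (hindered ester on a tertiary α-ketol; possible base-induced loss of the C6 ether). The fallback sets out from 18 and comes back at 27, and moves the acylation to the acyclic stage. The lithium alkoxide formed when 20 adds to 18 is acylated in the same flask by 8 (−78 → 0 °C) to give (4S,5R,10E)-3-methoxy-5-(methoxymethoxy)-4-methyl-9-(triethylsilyloxy)dodeca-1,2,10-trien-7-yn-4-yl 2-methoxy-4-(methoxymethoxy)-6-methylbenzoate F7. Dilute HCl/THF gives (4S,5R,10E)-9-hydroxy-5-(methoxymethoxy)-4-methyl-3-oxododeca-1,10-dien-7-yn-4-yl 2-methoxy-4-(methoxymethoxy)-6-methylbenzoate F8. MnO2 gives (4S,5R,10E)-5-(methoxymethoxy)-4-methyl-3,9-dioxododeca-1,10-dien-7-yn-4-yl 2-methoxy-4-(methoxymethoxy)-6-methylbenzoate F9. DABCO (0.3 equiv, CH2Cl2, rt, no silylation needed) then gives 27 directly.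

**Further compounds**
F1 | step 12 | (4S,5R,10E)-1-(dimethylamino)-4,9-dihydroxy-5-(methoxymethoxy)-4-methyldodec-10-en-7-yn-3-one | CN(C)CCC(=O)[C@@](C)(O)[C@H](OCOC)CC#CC(O)/C=C/C
F2 | step 12 | (4S,5R,10E)-1-(dimethylamino)-4-hydroxy-5-(methoxymethoxy)-4-methyldodec-10-en-7-yne-3,9-dione | CN(C)CCC(=O)[C@@](C)(O)[C@H](OCOC)CC#CC(=O)/C=C/C
F3 | step 12 | (5R,6S)-2-[(dimethylamino)methyl]-5-(methoxymethoxy)-6-methyl-3-[(3E)-2-oxopent-3-en-1-ylidene]-6-(trimethylsilyloxy)cyclohexan-1-one | CN(C)CC1C(=O)[C@@](C)(O[Si](C)(C)C)[C@H](OCOC)CC1=CC(=O)/C=C/C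
F4 | step 10 | (3R,4R,9E)-4-(methoxymethoxy)-3-methyl-8-(triethylsilyloxy)undec-9-ene-1,6-diyn-3-ol | C#C[C@@](C)(O)[C@H](OCOC)CC#CC(O[Si](CC)(CC)CC)/C=C/C
F5 | step 10 | (3S,4R,9E)-3-hydroxy-4-(methoxymethoxy)-3-methyl-8-(triethylsilyloxy)undec-9-en-6-yn-2-one | CC(=O)[C@@](C)(O)[C@H](OCOC)CC#CC(O[Si](CC)(CC)CC)/C=C/C
F6 | step 10 | (4S,5R,10E)-4-hydroxy-5-(methoxymethoxy)-4-methyl-9-(triethylsilyloxy)dodeca-1,10-dien-7-yn-3-one | C=CC(=O)[C@@](C)(O)[C@H](OCOC)CC#CC(O[Si](CC)(CC)CC)/C=C/C
F7 | step 13 | (4S,5R,10E)-3-methoxy-5-(methoxymethoxy)-4-methyl-9-(triethylsilyloxy)dodeca-1,2,10-trien-7-yn-4-yl 2-methoxy-4-(methoxymethoxy)-6-methylbenzoate | C=C=C(OC)[C@@](C)(OC(=O)c1c(C)cc(OCOC)cc1OC)[C@H](OCOC)CC#CC(O[Si](CC)(CC)CC)/C=C/C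
F8 | step 13 | (4S,5R,10E)-9-hydroxy-5-(methoxymethoxy)-4-methyl-3-oxododeca-1,10-dien-7-yn-4-yl 2-methoxy-4-(methoxymethoxy)-6-methylbenzoate | C=CC(=O)[C@@](C)(OC(=O)c1c(C)cc(OCOC)cc1OC)[C@H](OCOC)CC#CC(O)/C=C/C
F9 | step 13 | (4S,5R,10E)-5-(methoxymethoxy)-4-methyl-3,9-dioxododeca-1,10-dien-7-yn-4-yl 2-methoxy-4-(methoxymethoxy)-6-methylbenzoate | C=CC(=O)[C@@](C)(OC(=O)c1c(C)cc(OCOC)cc1OC)[C@H](OCOC)CC#CC(=O)/C=C/C
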